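**Retrosynth overview**
1. Rivularin A (10) ⇐ silyl biindole 7: one NBS operation exchanges C2'–SiEt3 for C2'–Br (ipso) and brominates C3–H and C2–H of the N1-linked indole.
2. 7 ⇐ 3,4-dibromo-2-iodoaniline (2) + 5-bromo-1-[(triethylsilyl)ethynyl]indole (6): a Larock heteroannulation forms C3a'–C3' and N1'–C2'.
3. Feature used: in the primed pyrrole ring the neighbouring carbons C3' and C2' bear N1 of the 2,3,5-tribromoindole and a bromine. They are read as the two carbons of an alkyne with N1 at one end and SiEt3, a placeholder for bromine, at the other, so the congested N1–C3' bond exists before the ring is built around it.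
4. 6 ⇐ 5-bromoindole (5) + (bromoethynyl)triethylsilane (4, from triethylsilylacetylene 3); 2 ⇐ 3-bromo-2-iodoaniline (1) by para-bromination.
5. Ring order: both benzene rings and the unprimed pyrrole ring are bought; the primed pyrrole ring is the only ring formed (step 4).

Key step: step 4

Assumption 1: the target SMILES carries no descriptor for the N1–C3' axis; should rotation about this axis be slow, the route gives the racemate.
Assumption 2: in step 5 the brominations are listed in the order C3, C2' (ipso), C2; exchanging the first two changes only which tetrabromide is the first intermediate, not the outcome.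

**Route**

Step 1
Reactants: 1 3-bromo-2-iodoaniline
Product: 2 3,4-dibromo-2-iodoaniline
Conditions: NBS (1.0 equiv), DMF, 0 °C to rt, dark
Reagents that add atoms: N-bromosuccinimide, O=C1CCC(=O)N1Br
Why: Electrophilic aromatic bromination directed by the amino group, whose para position (C4) is free while one ortho position is blocked by iodine, so NBS in DMF should give mainly the 4-bromo compound, with attack at the open ortho position C6 as the minor competitor.

Step 2
Reactants: 3 triethylsilylacetylene
Product: 4 (bromoethynyl)triethylsilane
Conditions: NBS (1.1 equiv), AgNO3 (10 mol%), acetone, rt, dark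
Reagents that add atoms: N-bromosuccinimide, O=C1CCC(=O)N1Br
Why: AgNO3-catalysed bromination of a terminal alkyne through its silver acetylide, a standard route to silyl bromoalkynes that leaves the C–Si bond untouched.

Step 3
Reactants: 4 (bromoethynyl)triethylsilane; 5 5-bromoindole
Product: 6 5-bromo-1-[(triethylsilyl)ethynyl]-1H-indole
Conditions: CuSO4·5H2O (15 mol%), 1,10-phenanthroline (30 mol%), K3PO4 (2 equiv), 4 (1.3 equiv), toluene, 80 °C
Reagents that add atoms: none
Why: Copper-catalysed N-alkynylation of an azole N–H with a bromoalkyne, in which the copper indolide should react with the sp C–Br bond far faster than with the aryl C5–Br bond, and the silyl cap keeps the alkyne terminus inert.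

Step 4
Reactants: 2 3,4-dibromo-2-iodoaniline; 6 5-bromo-1-[(triethylsilyl)ethynyl]-1H-indole
Product: 7 4',5,5'-tribromo-2'-(triethylsilyl)-1'H-1,3'-biindole
Conditions: Pd(OAc)2 (10 mol%), LiCl (1 equiv), Na2CO3 (3 equiv), 6 (1.3 equiv), degassed DMF, 100 °C, argon
Reagents that add atoms: none
Why: Pd(OAc)2 is reduced in the flask to zerovalent palladium, which inserts into the C–I bond of 2; the arylpalladium iodide adds syn across alkyne 6 with the aryl carbon (future C3a') going to the N1-bearing carbon (future C3') and palladium to the silylated carbon (future C2'), after which the aniline nitrogen binds palladium, base removes HI, and C–N reductive elimination from the six-membered aza-palladacycle forms N1'–C2' and returns zerovalent palladium. The closest known reaction is the Larock heteroannulation of 2-iodoanilines with silyl-substituted internal alkynes, which places silicon at C2 of the indole; the N-alkynylindole partner and the iodide flanked by NH2 and Br widen the usual substrate range without leaving the reaction type. The one ring formed, the primed pyrrole ring, is closed by intermolecular carbopalladation followed by intramolecular C–N reductive elimination, a formal [3+2] annulation. No stereocentre is created. Two selectivities are needed: C–I must react before any of the three C–Br bonds, which the weaker C–I bond and phosphine-free palladium at 100 °C or below should secure, and the alkyne must insert with silicon next to palladium, which the bulk of Et3Si and the polarisation of the N-alkynyl group (electrophilic N-bearing carbon) both favour. Because iodine sits between NH2 and Br, C3a' is fixed next to C4'–Br and no 4'/6'-bromo regioisomer can arise.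

Step 5
Reactants: 7 4',5,5'-tribromo-2'-(triethylsilyl)-1'H-1,3'-biindole
Product: 10 rivularin A, via tetrabromo silyl biindole 8 (not isolated), via pentabromo biindole 9 (not isolated)
Conditions: NBS (3.1 equiv, in portions), THF, −78 °C to rt, dark; aq. Na2S2O3/NaHCO3 work-up
Reagents that add atoms: N-bromosuccinimide, O=C1CCC(=O)N1Br
Why: Three electrophilic brominations with NBS are expected: at C3 of the N1-substituted indole (the most nucleophilic site), ipso-bromodesilylation at C2' (C3' is blocked and the C–Si bond stabilises the cation formed on attack at C2'), and last at C2 of the 3-bromoindole, while the benzo rings are deactivated by the bromines they already carry.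

**Compound list**
1 | 3-bromo-2-iodoaniline | Nc1cccc(Br)c1I | starting material
2 | 3,4-dibromo-2-iodoaniline | Nc1ccc(Br)c(Br)c1I | intermediate
3 | triethylsilylacetylene | CC[Si](CC)(CC)C#C | starting material
4 | (bromoethynyl)triethylsilane | CC[Si](CC)(CC)C#CBr | intermediate
5 | 5-bromoindole | Brc1ccc2[nH]ccc2c1 | starting material
6 | 5-bromo-1-[(triethylsilyl)ethynyl]-1H-indole | CC[Si](CC)(CC)C#Cn1ccc2cc(Br)ccc21 | intermediate
7 | 4',5,5'-tribromo-2'-(triethylsilyl)-1'H-1,3'-biindole | CC[Si](CC)(CC)c1[nH]c2ccc(Br)c(Br)c2c1-n1ccc2cc(Br)ccc21 | intermediate
8 | 3,4',5,5'-tetrabromo-2'-(triethylsilyl)-1'H-1,3'-biindole | CC[Si](CC)(CC)c1[nH]c2ccc(Br)c(Br)c2c1-n1cc(Br)c2cc(Br)ccc21 | intermediate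
9 | 2',3,4',5,5'-pentabromo-1'H-1,3'-biindole | Brc1[nH]c2ccc(Br)c(Br)c2c1-n1cc(Br)c2cc(Br)ccc21 | intermediate
10 | rivularin A (2,2',3,4',5,5'-hexabromo-1'H-1,3'-biindole) | Brc1ccc2c(c1)c(Br)c(Br)n2-c1c(Br)[nH]c2ccc(Br)c(Br)c12 | target

**Step count**
Total steps: 5. Longest linear sequence: 4 (steps 2, 3, 4, 5, from 3 to 10).

**Steps most likely to fail**

1. Step 4. Oxidative addition at the doubly flanked C–I bond or the intermolecular insertion may be slow. That would leave time for palladium to insert into C–Br bonds (oligomerisation), for the N-alkynylindole to hydrate or decompose, or for insertion with reversed regiochemistry.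
Fallback, setting out from 5 and 2 and returning at 9: 5 is N-alkylated with bromoacetaldehyde diethyl acetal (NaH, DMF, 60 °C) to 5-bromo-1-(2,2-diethoxyethyl)-1H-indole F1. The acetal is hydrolysed (aq. HCl, THF) to (5-bromo-1H-indol-1-yl)acetaldehyde F2. F2 and aniline 2 are heated with Pd(OAc)2 and DABCO in DMF at 85 °C and worked up with aq. NaHCO3. Condensation should give the enamine (E)-3,4-dibromo-N-[2-(5-bromo-1H-indol-1-yl)ethenyl]-2-iodoaniline F3, not isolated, which should close by intramolecular Heck-type arylation at the N1-bearing carbon to 4',5,5'-tribromo-1'H-1,3'-biindole F4. F4 under the NBS conditions of step 5 should be brominated at C2'–H and C3 to reach 9 and then at C2 to give 10. The C3a'–C3' bond here forms intramolecularly on an enamine whose connectivity is fixed by the aldehyde, so alkyne stability and insertion regiochemistry no longer matter. This fallback still needs oxidative addition at the same flanked C–I bond, so it does not answer a failure at that stage.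

2. Step 5. The third bromination (C2 of the deactivated 3-bromoindole) may stall. Forcing it with more reagent may cause bromination of the benzo rings or oxidative breakdown of the N–H indole through a 3'-bromoindolenine.
Fallback, setting out from 9 and returning at 10: 7 is treated with only 2.0 equiv of NBS and 9 is isolated. 9 is then deprotonated with LiN(iPr)2 (2.2 equiv, the first equivalent removing N1'–H) in THF at −78 °C to the C2,N1'-dilithio derivative of 9 F5. F5 is quenched with 1,2-dibromotetrachloroethane and then aq. NH4Cl to give 10. C2–H, flanked by N1 and C3–Br, is the most acidic C–H, so the last bromine is placed by deprotonation instead of electrophilic attack.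

3. Step 3. Cupration of the weakly acidic N–H of a simple indole may be slow compared with homocoupling or decomposition of the bromoalkyne, giving low conversion.
Fallback, setting out from 3 and 5 and returning at 6: aerobic oxidative N-alkynylation of 5 (used in excess and recovered) with the terminal alkyne 3, using CuCl2 (20 mol%), pyridine (2 equiv), Na2CO3 (2 equiv), O2 (1 atm), toluene, 70 °C, with slow addition of 3. This gives 6 directly and bypasses bromoalkyne 4 (new compounds: none F0).

**Further compounds**
F1 | step 4 | 5-bromo-1-(2,2-diethoxyethyl)-1H-indole | CCOC(Cn1ccc2cc(Br)ccc21)OCC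
F2 | step 4 | (5-bromo-1H-indol-1-yl)acetaldehyde | O=CCn1ccc2cc(Br)ccc21
F3 | step 4 | (E)-3,4-dibromo-N-[2-(5-bromo-1H-indol-1-yl)ethenyl]-2-iodoaniline | Brc1ccc2c(c1)ccn2/C=C/Nc1ccc(Br)c(Br)c1I
F4 | step 4 | 4',5,5'-tribromo-1'H-1,3'-biindole | Brc1ccc2c(c1)ccn2-c1c[nH]c2ccc(Br)c(Br)c12
F5 | step 5 | C2,N1'-dilithio derivative of 2',3,4',5,5'-pentabromo-1'H-1,3'-biindole | [Li]c1c(Br)c2cc(Br)ccc2n1-c1c(Br)n([Li])c2ccc(Br)c(Br)c12
F0 | step 3 | none | none
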